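**Retrosynthetic overview**

1. Locants are those of the target name, (1R,3R,5R,7S,9S)-3-acetyl-4,4,7-trimethyl-9-(3-methylbut-2-en-1-yl)-9-(2-methylpropanoyl)tricyclo[5.3.1.0^{1,5}]undecane-8,10,11-trione: C1 quaternary ring-fusion carbon, C3 CH–acetyl, C4 CMe2, C5 ring-fusion CH, C6 CH2, C7 C–Me bridgehead, C9 C(prenyl)(acyl), C8/C10/C11 ketones.
2. Last bond: C9–prenyl, by exo-face palladium-catalysed C-allylation of the enolised acyl-dione 10.
3. Key step, both carbocycles from a flat arene in one operation: oxidative dearomative (5+2) radical annulation of 9. The oxidised, now electrophilic phloroglucinol carbon joins the internal vinyl carbon (C1–C5, cyclopentane first); C6 then closes on the methyl-bearing ring carbon (C6–C7, bicyclo[3.2.1]octane second); the three phenolic carbons end as the three ring ketones.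
4. 9 comes from acylphloroglucinol 3 and α-methylene ketone 8 by an enantioselective Friedel–Crafts conjugate addition/protonation that sets C3, the only stereocentre fed into the cascade.
5. 3 comes from 2-methylphloroglucinol by acylation (the six-membered ring is bought as the arene); 8 comes from mesityl oxide by vinyl conjugate addition, Mannich trapping and elimination.

Assumption: the antipode of the amine catalyst used in step 4 is the one that gives (3R)-9 (written below as the (S)-diamine), and 9 is drawn as the open hydroxy ketone although it equilibrates with its cyclic hemiketal.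

**Route**

Step 1
Reactants: 1 2-methylbenzene-1,3,5-triol; 2 2-methylpropanoyl chloride
Product: 3 1-(2,4,6-trihydroxy-3-methylphenyl)-2-methylpropan-1-one
Conditions: AlCl3 (3.5 equiv), PhNO2, 65 °C; aq. HCl work-up
Reagents that add atoms: none
Why: Friedel–Crafts C-acylation of the electron-rich triol, whose two free ring positions are equivalent and whose first acyl group deactivates the ring towards a second acylation; no stereocentre is formed.

Step 2
Reactants: 4 4-methylpent-3-en-2-one (mesityl oxide)
Product: 6 (±)-3-[(dimethylamino)methyl]-4,4-dimethylhex-5-en-2-one, via bromomagnesium enolate 5 (not isolated)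
Conditions: CH2=CHMgBr (1.2 equiv), CuBr·SMe2 (5 mol%), THF, −40 °C; then CH2=NMe2+ I− (1.3 equiv), −40 °C to rt
Reagents that add atoms: vinylmagnesium bromide C=C[Mg]Br; dimethyl(methylidene)ammonium iodide (Eschenmoser's salt) C=[N+](C)C.[I-]
Why: Copper-catalysed conjugate addition of the vinyl Grignard reagent builds the quaternary CMe2 carbon and delivers the enolate regiospecifically on the hindered side, where a Mannich reaction traps it; the stereocentre formed is racemic and is erased in step 3.

Step 3
Reactants: 6 (±)-3-[(dimethylamino)methyl]-4,4-dimethylhex-5-en-2-one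
Product: 8 4,4-dimethyl-3-methylidenehex-5-en-2-one, via quaternary ammonium iodide 7 (not isolated)
Conditions: MeI (3 equiv), Et2O, rt; then NaHCO3 (aq)/CH2Cl2, rt
Reagents that add atoms: none
Why: N-methylation followed by base-induced β-elimination of trimethylamine (E1cB, Hofmann-type) gives the α-methylene ketone; no stereocentre is present.

Step 4
Reactants: 3 1-(2,4,6-trihydroxy-3-methylphenyl)-2-methylpropan-1-one; 8 4,4-dimethyl-3-methylidenehex-5-en-2-one (1.5 equiv)
Product: 9 (3R)-4,4-dimethyl-3-{[2,4,6-trihydroxy-3-methyl-5-(2-methylpropanoyl)phenyl]methyl}hex-5-en-2-one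
Conditions: (S)-N1,N1-diethyl-3,3-dimethylbutane-1,2-diamine·TfOH (20 mol%), CHCl3, 25 °C
Reagents that add atoms: none
Why: Proposed new method: the primary amine of the catalyst converts 8 into an iminium ion, the single free ring carbon of 3 adds to its CH2 terminus (Friedel–Crafts conjugate addition), and the enamine so formed is protonated intramolecularly on one face by the ammonium arm of the catalyst, which sets C3 as (R), the closest known reaction type being chiral primary-amine-catalysed conjugate addition/enantioselective enamine protonation of α-substituted vinyl ketones with indoles and other soft nucleophiles.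

Step 5
Reactants: 9 (3R)-4,4-dimethyl-3-{[2,4,6-trihydroxy-3-methyl-5-(2-methylpropanoyl)phenyl]methyl}hex-5-en-2-one
Product: 10 (1R,3R,5R,7R)-3-acetyl-8-hydroxy-4,4,7-trimethyl-9-(2-methylpropanoyl)tricyclo[5.3.1.0^{1,5}]undec-8-ene-10,11-dione
Conditions: Mn(OAc)3·2H2O (2.5 equiv, portionwise), degassed AcOH (0.01 M), 23 °C
Reagents that add atoms: none
Why: Proposed new method: one-electron oxidation by Mn(OAc)3 turns the normally nucleophilic, tether-bearing ring carbon of the acylphloroglucinol into an electrophilic aryloxyl/α-keto radical (a vinylogous 1,3-dicarbonyl radical) that adds 5-exo to the internal vinyl carbon through a chair-like transition state with the acetyl group pseudo-equatorial (acetyl cis to the new C6H2, Beckwith–Houk model, closure accelerated by the gem-dimethyl group), the primary C6 radical then closes 5-exo on the methyl-bearing ring carbon rather than the acyl-bearing one (this keeps the chelated acyl-enol conjugation and gives the more stabilised radical, and a reversible first closure funnels material this way), and a second equivalent of oxidant converts the resulting hydroxyallyl radical into the enolised trione, so that C1, C5 and C7 follow from C3 and the ring geometry, the closest known reaction types being the Mn(OAc)3-mediated oxidative radical cyclisation of dearomatised prenylated acylphloroglucinols and the oxidative-dearomatisation-induced (5+2) cycloaddition of phenols with tethered alkenes.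

Step 6
Reactants: 10 (1R,3R,5R,7R)-3-acetyl-8-hydroxy-4,4,7-trimethyl-9-(2-methylpropanoyl)tricyclo[5.3.1.0^{1,5}]undec-8-ene-10,11-dione; 11 3-methylbut-2-en-1-yl acetate (prenyl acetate)
Product: 12 (1R,3R,5R,7S,9S)-3-acetyl-4,4,7-trimethyl-9-(3-methylbut-2-en-1-yl)-9-(2-methylpropanoyl)tricyclo[5.3.1.0^{1,5}]undecane-8,10,11-trione
Conditions: Pd(PPh3)4 (5 mol%), Et3N (1.2 equiv), THF, 40 °C
Reagents that add atoms: none
Why: Tsuji–Trost allylic alkylation in which the soft triketone enolate attacks the unsubstituted terminus of the prenyl–palladium complex (linear product; any O-prenyl enol ether re-ionises under zerovalent palladium and funnels to the C-alkylated trione) on the face of C9 opposite the two-carbon C5–C6 bridge, the open exo face of the bicyclo[3.2.1]octane, which places the prenyl group as in the target (9S).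

**Compound list**

1 | 2-methylbenzene-1,3,5-triol | Cc1c(O)cc(O)cc1O | starting material
2 | 2-methylpropanoyl chloride | CC(C)C(Cl)=O | starting material
3 | 1-(2,4,6-trihydroxy-3-methylphenyl)-2-methylpropan-1-one | CC(C)C(=O)c1c(O)cc(O)c(C)c1O | intermediate
4 | 4-methylpent-3-en-2-one | CC(=O)C=C(C)C | starting material
5 | bromomagnesium 4,4-dimethylhexa-2,5-dien-2-olate | C=CC(C)(C)C=C(C)O[Mg]Br | intermediate
6 | (±)-3-[(dimethylamino)methyl]-4,4-dimethylhex-5-en-2-one | CC(=O)C(CN(C)C)C(C)(C)C=C | intermediate
7 | (±)-(2-acetyl-3,3-dimethylpent-4-en-1-yl)trimethylammonium iodide | CC(=O)C(C[N+](C)(C)C)C(C)(C)C=C.[I-] | intermediate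
8 | 4,4-dimethyl-3-methylidenehex-5-en-2-one | CC(=O)C(=C)C(C)(C)C=C | intermediate
9 | (3R)-4,4-dimethyl-3-{[2,4,6-trihydroxy-3-methyl-5-(2-methylpropanoyl)phenyl]methyl}hex-5-en-2-one | CC(=O)[C@H](Cc1c(O)c(C)c(O)c(C(=O)C(C)C)c1O)C(C)(C)C=C | intermediate
10 | (1R,3R,5R,7R)-3-acetyl-8-hydroxy-4,4,7-trimethyl-9-(2-methylpropanoyl)tricyclo[5.3.1.0^{1,5}]undec-8-ene-10,11-dione | CC(=O)[C@@H]1C[C@]23C(=O)[C@](C)(C[C@@H]2C1(C)C)C(O)=C(C(=O)C(C)C)C3=O | intermediate
11 | 3-methylbut-2-en-1-yl acetate | CC(=O)OCC=C(C)C | starting material
12 | (1R,3R,5R,7S,9S)-3-acetyl-4,4,7-trimethyl-9-(3-methylbut-2-en-1-yl)-9-(2-methylpropanoyl)tricyclo[5.3.1.0^{1,5}]undecane-8,10,11-trione | CC(=O)[C@@H]1C[C@]23C(=O)[C@](C)(C[C@@H]2C1(C)C)C(=O)[C@](CC=C(C)C)(C(=O)C(C)C)C3=O | target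

**Step count and risks**

Total step count: 6. Longest linear sequence: 5 steps (4 → 6 → 8 → 9 → 10 → 12).

Most at risk is step 5. The stabilised aryloxyl radical may dimerise or be over-oxidised to a quinone methide before it cyclises, the second closure may compete at the acyl-bearing carbon, and the cis preference between C3 and C5 may be modest. The minor diastereomer carries the mirror-image core with the same C3 and is removed by chromatography, so the enantiomeric purity of 10 equals that of 9. The fallback sets out from 9 and comes back at 10. N-Chlorosuccinimide (CH2Cl2, −20 °C) chlorinates the tether-bearing ring carbon to give 6-[(2R)-2-acetyl-3,3-dimethylpent-4-en-1-yl]-6-chloro-3,5-dihydroxy-2-methyl-4-(2-methylpropanoyl)cyclohexa-2,4-dien-1-one F1. A chloride on the methyl-bearing carbon serves equally, because both give the same delocalised radical. CuCl (20 mol%) with tris(2-pyridylmethyl)amine in degassed 1,2-dichloroethane at 60 °C then runs an atom-transfer radical cyclisation: monovalent copper abstracts chlorine, the same two 5-exo closures follow, chlorine is returned to the last radical, and the α-chloro alcohol loses HCl to give 10. The radical is thus made reductively from a C–Cl bond, with no free oxidant present.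

Second is step 4. Iminium formation with the bulky α-tert-alkyl enone may be slow, acid-catalysed background addition may erode the ee, and 9 must be kept below 30 °C and away from strong acid because dehydration of its hemiketal to a 4H-chromene would erase C3. The fallback sets out from 3 and 8 and comes back at 9. Sc(OTf)3 (5 mol%) in MeCN at 25 °C gives racemic 4,4-dimethyl-3-{[2,4,6-trihydroxy-3-methyl-5-(2-methylpropanoyl)phenyl]methyl}hex-5-en-2-one F2. Preparative supercritical-fluid chromatography on a chiral stationary phase then delivers 9. The unwanted (3S)-4,4-dimethyl-3-{[2,4,6-trihydroxy-3-methyl-5-(2-methylpropanoyl)phenyl]methyl}hex-5-en-2-one F3 is racemised by enolisation (DBU, toluene, 60 °C) and recycled.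

Third is step 6. The quaternary centre is crowded, and O-alkylation or attack at the substituted prenyl terminus could intervene. The fallback sets out from 10 and comes back at 12. Allyl acetate with Pd(PPh3)4 and Et3N in THF gives (1R,3R,5R,7S,9S)-3-acetyl-4,4,7-trimethyl-9-(2-methylpropanoyl)-9-(prop-2-en-1-yl)tricyclo[5.3.1.0^{1,5}]undecane-8,10,11-trione F4. The smaller, symmetrical allyl unit has no regiochemical issue, and any O-allyl enol ether converges on the same compound by Claisen rearrangement on heating in toluene. Cross-metathesis with 2-methylbut-2-ene and second-generation Grubbs catalyst (5 mol%, CH2Cl2, 40 °C) then gives 12.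

**Further compounds**

F1 | step 5 | 6-[(2R)-2-acetyl-3,3-dimethylpent-4-en-1-yl]-6-chloro-3,5-dihydroxy-2-methyl-4-(2-methylpropanoyl)cyclohexa-2,4-dien-1-one (either configuration at C6) | CC(=O)[C@H](CC1(Cl)C(=O)C(C)=C(O)C(C(=O)C(C)C)=C1O)C(C)(C)C=C
F2 | step 4 | racemic 4,4-dimethyl-3-{[2,4,6-trihydroxy-3-methyl-5-(2-methylpropanoyl)phenyl]methyl}hex-5-en-2-one | CC(=O)C(Cc1c(O)c(C)c(O)c(C(=O)C(C)C)c1O)C(C)(C)C=C
F3 | step 4 | (3S)-4,4-dimethyl-3-{[2,4,6-trihydroxy-3-methyl-5-(2-methylpropanoyl)phenyl]methyl}hex-5-en-2-one | CC(=O)[C@@H](Cc1c(O)c(C)c(O)c(C(=O)C(C)C)c1O)C(C)(C)C=C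
F4 | step 6 | (1R,3R,5R,7S,9S)-3-acetyl-4,4,7-trimethyl-9-(2-methylpropanoyl)-9-(prop-2-en-1-yl)tricyclo[5.3.1.0^{1,5}]undecane-8,10,11-trione | CC(=O)[C@@H]1C[C@]23C(=O)[C@](C)(C[C@@H]2C1(C)C)C(=O)[C@](CC=C)(C(=O)C(C)C)C3=O
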